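The α-methylene-γ-lactone ring (O–C6–C7–C11–C12; germacranolide numbering, ring C1–C10, lactone C11–C13) is broken at C7–C11. In the target this bond lies anti to the C8–O bond and O6 carries C12, so C7/C8 is read as a trans-epoxide and C11 as the carbanion of an O6-bound phosphonoacetate. In one flask the carbanion opens the epoxide at C7 (5-exo-tet, inversion), closing the lactone and freeing the C8 hydroxyl for the side-chain ester, and formaldehyde converts the phosphonate into C11=C13. The precursor is the ten-membered 4,5:7,8-diepoxy dienoate, closed at C1–C2 by Stille coupling; both epoxides are set from the C6 carbinol by directed epoxidations.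

Key step: step 13

Remark: every intermediate is numbered as the target (C14 = ester carbon on C10, C15 = methyl on C4); in step 1 the ligand antipode is the one that delivers the 3S alcohol.

Step 1
Reactants: 1 3-(trimethylsilyl)prop-2-ynal; 2 1-methoxy-1-(trimethylsilyloxy)ethene
Product: 4 methyl (3S)-3-hydroxypent-4-ynoate, via bis-silyl aldol adduct 3 (not isolated)
Conditions: Ti(OiPr)4 (2 mol%), Schiff-base ligand from 2-amino-2'-hydroxy-1,1'-binaphthyl and 3-bromo-5-tert-butylsalicylaldehyde (2.2 mol%), 3,5-di-tert-butylsalicylic acid (2 mol%), Et2O, −10 °C; then K2CO3 (cat.), MeOH, rt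
Reagents that add atoms: none
Why: Catalytic enantioselective Mukaiyama acetate aldol addition to the ynal, in which the chiral titanium Schiff-base complex blocks one aldehyde face and so sets C9 (3S here), followed by methanolysis of the O–Si and alkynyl C–Si bonds.

Step 2
Reactants: 4 methyl (3S)-3-hydroxypent-4-ynoate
Product: 5 methyl (3S)-3-(tert-butyldimethylsilyloxy)pent-4-ynoate
Conditions: TBSCl, imidazole, DMF, rt
Reagents that add atoms: tert-butyldimethylsilyl chloride, CC(C)(C)[Si](C)(C)Cl
Why: Standard silyl ether formation protects O9 for the whole route without touching the stereocentre.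

Step 3
Reactants: 5 methyl (3S)-3-(tert-butyldimethylsilyloxy)pent-4-ynoate
Product: 6 methyl (3R)-3-(tert-butyldimethylsilyloxy)-2-(hydroxymethylidene)pent-4-ynoate (enol form of the 2-formyl ester)
Conditions: LDA (2.2 equiv), THF, −78 °C; HCO2Me, −78 → −40 °C; AcOH
Reagents that add atoms: methyl formate, COC=O
Why: Crossed Claisen condensation of the ester enolate (acetylide–enolate dianion) with methyl formate introduces C1 at C10; the β-silyloxy enolate should not eliminate at −78 °C, and the acidic product returns its proton to the acetylide.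

Step 4
Reactants: 6 methyl (3R)-3-(tert-butyldimethylsilyloxy)-2-(hydroxymethylidene)pent-4-ynoate
Product: 7 methyl (2E,3R)-3-(tert-butyldimethylsilyloxy)-2-[(trifluoromethylsulfonyloxy)methylidene]pent-4-ynoate
Conditions: Me4NOH (aq), Tf2O, toluene, 5 °C
Reagents that add atoms: trifluoromethanesulfonic anhydride, O=S(=O)(OS(=O)(=O)C(F)(F)F)C(F)(F)F
Why: Schotten–Baumann-type O-triflation of the enolate with a non-coordinating cation, whose extended (non-chelated) form should place OTf trans to the ester and thus fix the C10=C1 geometry that the ring needs.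

Step 5
Reactants: 8 (2E)-3-methylpent-2-en-4-yn-1-ol
Product: 9 (2E)-3-methyl-5-(tributylstannyl)pent-2-en-4-yn-1-ol
Conditions: n-BuLi (2.05 equiv), THF, −78 °C; Bu3SnCl (1.0 equiv), −78 °C → rt
Reagents that add atoms: tributyltin chloride, CCCC[Sn](Cl)(CCCC)CCCC
Why: C-stannylation of the acetylide carbon of the alkoxide–acetylide dianion gives the alkynylstannane.

Step 6
Reactants: 9 (2E)-3-methyl-5-(tributylstannyl)pent-2-en-4-yn-1-ol
Product: 11 (2E,4Z)-3-methyl-5-(tributylstannyl)penta-2,4-dien-1-ol, via stannyl zirconocene adduct 10 (not isolated)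
Conditions: Cp2Zr(H)Cl (2.2 equiv), THF, rt; then H2O
Reagents that add atoms: none
Why: syn-Hydrozirconation of the stannylalkyne puts zirconium on the tin-bearing carbon, and protonolysis with retention gives the Z-vinylstannane (future C2=C3); the first equivalent is consumed by the hydroxyl.

Step 7
Reactants: 11 (2E,4Z)-3-methyl-5-(tributylstannyl)penta-2,4-dien-1-ol
Product: 12 (2E,4Z)-3-methyl-5-(tributylstannyl)penta-2,4-dienal
Conditions: MnO2, CH2Cl2, rt
Reagents that add atoms: none
Why: Allylic alcohol oxidation with MnO2 gives the enal (C6) and should leave the vinylstannane and both alkene geometries intact.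

Step 8
Reactants: 7 methyl (2E,3R)-3-(tert-butyldimethylsilyloxy)-2-[(trifluoromethylsulfonyloxy)methylidene]pent-4-ynoate; 12 (2E,4Z)-3-methyl-5-(tributylstannyl)penta-2,4-dienal
Product: 15 methyl (2E,3R,4E,6S,7E,9Z)-3-(tert-butyldimethylsilyloxy)-6-hydroxy-8-methyl-10-(tributylstannyl)-2-[(trifluoromethylsulfonyloxy)methylidene]deca-4,7,9-trienoate, via alkenylborane 13 (not isolated), via alkenylzinc 14 (not isolated)
Conditions: Cy2BH, toluene, 0 °C → rt; Me2Zn, −78 °C; (−)-MIB (5 mol%), then 12, −20 °C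
Reagents that add atoms: none
Why: Hydroboration of the terminal alkyne, boron-to-zinc exchange and amino-alcohol-catalysed asymmetric alkenylzinc 1,2-addition to the enal form C6–C7 together with the E-C7=C8 alkene, (−)-MIB being expected to direct attack to the aldehyde face that gives the 6S carbinol.

Step 9
Reactants: 15 open-chain trienol (6S)
Product: 16 methyl (2E,3S)-3-(tert-butyldimethylsilyloxy)-3-{(2S,3R)-3-[(1R,2E,4Z)-1-hydroxy-3-methyl-5-(tributylstannyl)penta-2,4-dienyl]oxiran-2-yl}-2-[(trifluoromethylsulfonyloxy)methylidene]propanoate (7R,8S-epoxide)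
Conditions: Ti(OiPr)4 (20 mol%), D-(−)-DIPT (24 mol%), TBHP, 4 Å MS, CH2Cl2, −20 °C
Reagents that add atoms: tert-butyl hydroperoxide, CC(C)(C)OO
Why: Sharpless asymmetric epoxidation as a matched, reagent-controlled step: for the 6S carbinol D-(−)-tartrate is the fast combination at the E-C7=C8 alkene and the slow one at C4=C5, so oxygen should go only to C7=C8, erythro to the C6 hydroxyl, while any 6R epimer is left behind by kinetic resolution.

Step 10
Reactants: 16 7,8-epoxy dienol
Product: 17 open-chain (4R,5R,6S,7R,8S,9S)-4,5:7,8-diepoxy alcohol carrying the C1 enol triflate and the C2 Z-vinylstannane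
Conditions: VO(acac)2 (5 mol%), TBHP, CH2Cl2, 0 °C
Reagents that add atoms: tert-butyl hydroperoxide, CC(C)(C)OO
Why: Hydroxyl-directed vanadium-catalysed epoxidation of the one remaining allylic alkene; A(1,3) strain between the C15 methyl and the C6 substituents holds H6 near the alkene plane, so oxygen is delivered to the face that gives the threo (4R,5R) epoxy alcohol.

Step 11
Reactants: 17 open-chain diepoxy alcohol
Product: 18 methyl (1(10)E,2Z,4R,5R,6S,7R,8S,9S)-9-(tert-butyldimethylsilyloxy)-4,5:7,8-diepoxy-6-hydroxy-4-methylcyclodeca-1(10),2-diene-10-carboxylate (target numbering)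
Conditions: Pd(PPh3)4 (10 mol%), Cu(O2CC4H3S) (copper thiophene-2-carboxylate, 1.5 equiv), [NBu4][Ph2PO2] (1.5 equiv), DMF, 1 mM, rt
Reagents that add atoms: none
Why: Intramolecular Stille–Migita coupling of the activated E-enol triflate with the Z-vinylstannane closes the ten-membered ring at C1–C2 with retention at both alkenes; high dilution should suppress oligomers, the phosphinate removes the Lewis-acidic tin by-product, and fast oxidative addition into the enol triflate should keep zerovalent palladium away from the vinyl epoxide.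

Step 12
Reactants: 18 macrocyclic diepoxy alcohol; 19 (diethoxyphosphoryl)acetic acid
Product: 20 6-O-[(diethoxyphosphoryl)acetyl] ester of 18
Conditions: DCC, DMAP (cat.), CH2Cl2, 0 °C → rt
Reagents that add atoms: none
Why: Steglich esterification of the only free hydroxyl (C6) tethers the future C11/C12 unit to O6 under neutral conditions that spare both epoxides.

Step 13
Reactants: 20 macrocyclic 6-O-phosphonoacetate
Product: 22 methyl (1(10)E,2Z,4R,5R,6S,7R,8S,9S)-9-(tert-butyldimethylsilyloxy)-4,5-epoxy-8-hydroxygermacra-1(10),2,11(13)-trien-12,6-olid-14-oate, via α-phosphono lactone 21 (not isolated)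
Conditions: NaH (1.1 equiv), THF, 0 → 60 °C; then (CH2O)n, 0 °C → rt
Reagents that add atoms: formaldehyde (as paraformaldehyde), C=O
Why: Sodium hydride gives the phosphonoacetate carbanion (C11), which opens the trans-7,8-epoxide at C7 by intramolecular SN2 attack with inversion; the C8 alkoxide is at once protonated by the now doubly activated C11–H of 21, so that a stabilised phosphonate anion and not an alkoxide is carried into the Horner–Wadsworth–Emmons reaction with formaldehyde that installs C11=C13. The closest known reactions are the opening of epoxides by phosphonoacetate anions (first stage of the Wadsworth–Emmons cyclopropanation and of α-phosphono-γ-lactone syntheses), epoxynitrile-type cyclisations of tethered stabilised carbanions, and the phosphonate/formaldehyde route to α-methylene lactones. The lactone ring O–C6–C7–C11–C12 closes in the 5-exo-tet mode, the breaking C7–O bond lying outside the new ring. C7 (R) is set by inversion at the epoxide carbon and C8 (S) is retained, so both trace back to the tartrate-controlled epoxidation of step 9, and the trans ring fusion follows because the erythro epoxy alcohol places C6–O anti to C7–O across an extended C5–C6–C7–C8 segment. The step needs attack at C7 rather than at C8 (6-endo), at C5 (5-exo on the other epoxide, but neopentyl next to quaternary C4 and leading to a cis lactone) or at C4 (tertiary), and it needs the carbanion to leave the dienoate alone; ring-size preference, sterics and the twisted dienoate should secure this, and the internal proton transfer should suppress silyl migration from O9 and translactonisation to O8.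

Step 14
Reactants: 23 methyl angelate (methyl (2Z)-2-methylbut-2-enoate)
Product: 24 (2Z)-2-methylbut-2-en-1-ol
Conditions: DIBAL-H (2.2 equiv), CH2Cl2, −78 → 0 °C; Rochelle salt
Reagents that add atoms: none
Why: Hydride reduction of the conjugated ester to the allylic alcohol at low temperature should keep the Z (angelate) geometry.

Step 15
Reactants: 24 (2Z)-2-methylbut-2-en-1-ol
Product: 25 [(2R,3S)-2,3-dimethyloxiran-2-yl]methanol
Conditions: Ti(OiPr)4 (10 mol%), D-(−)-DET (12 mol%), TBHP, 4 Å MS, CH2Cl2, −20 °C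
Reagents that add atoms: tert-butyl hydroperoxide, CC(C)(C)OO
Why: Sharpless asymmetric epoxidation of the trisubstituted Z-allylic alcohol; D-(−)-tartrate delivers oxygen to the face that gives the (2R,3S) epoxy alcohol, so both side-chain stereocentres are reagent-controlled.

Step 16
Reactants: 25 [(2R,3S)-2,3-dimethyloxiran-2-yl]methanol
Product: 26 (2S,3S)-2,3-dimethyloxirane-2-carboxylic acid
Conditions: RuCl3·xH2O (2 mol%), NaIO4 (3 equiv), MeCN/EtOAc/H2O, rt
Reagents that add atoms: water, O
Why: Ruthenium tetroxide oxidation (catalytic RuCl3 with periodate) takes the primary alcohol through the aldehyde hydrate to the acid without opening the epoxide; the C2 descriptor becomes S only through the priority change.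

Step 17
Reactants: 22 8-hydroxy α-methylene lactone; 26 (2S,3S)-2,3-dimethyloxirane-2-carboxylic acid
Product: 27 methyl (1(10)E,2Z,4R,5R,6S,7S,8S,9S)-9-(tert-butyldimethylsilyloxy)-8-[(2S,3S)-2,3-dimethyloxirane-2-carbonyloxy]-4,5-epoxygermacra-1(10),2,11(13)-trien-12,6-olid-14-oate
Conditions: DCC, DMAP, CH2Cl2, rt
Reagents that add atoms: none
Why: Steglich esterification of the only free hydroxyl (C8, liberated by the key step) with the epoxy acid, which has no α-hydrogen and cannot epimerise.

Step 18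
Reactants: 27 9-O-silyl ether of the target
Product: 28 methyl (1(10)E,2Z,4R,5R,6S,7R,8S,9S)-8-[(2S,3S)-2,3-dimethyloxirane-2-carbonyloxy]-4,5-epoxy-9-hydroxygermacra-1(10),2,11(13)-trien-12,6-olid-14-oate (CNP0131597.1)
Conditions: HF·pyridine, pyridine, THF, 0 °C
Reagents that add atoms: none
Why: Pyridine-buffered fluoride cleavage of the silyl ether frees the C9 hydroxyl under conditions that should be mild enough for the dienyl epoxide, the epoxy ester and the α-methylene lactone.

Compound list

1 | 3-(trimethylsilyl)prop-2-ynal | C[Si](C)(C)C#CC=O | starting material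
2 | 1-methoxy-1-(trimethylsilyloxy)ethene | C=C(OC)O[Si](C)(C)C | starting material
3 | methyl (3S)-5-(trimethylsilyl)-3-(trimethylsilyloxy)pent-4-ynoate | C[Si](C)(C)C#C[C@@H](O[Si](C)(C)C)CC(=O)OC | intermediate (not isolated)
4 | methyl (3S)-3-hydroxypent-4-ynoate | C#C[C@@H](O)CC(=O)OC | intermediate
5 | methyl (3S)-3-(tert-butyldimethylsilyloxy)pent-4-ynoate | C#C[C@@H](O[Si](C)(C)C(C)(C)C)CC(=O)OC | intermediate
6 | methyl (3R)-3-(tert-butyldimethylsilyloxy)-2-(hydroxymethylidene)pent-4-ynoate (enol of the 2-formyl ester) | C#C[C@@H](O[Si](C)(C)C(C)(C)C)C(C(=O)OC)=CO | intermediate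
7 | methyl (2E,3R)-3-(tert-butyldimethylsilyloxy)-2-[(trifluoromethylsulfonyloxy)methylidene]pent-4-ynoate | C#C[C@@H](O[Si](C)(C)C(C)(C)C)/C(C(=O)OC)=C\OS(=O)(=O)C(F)(F)F | intermediate
8 | (2E)-3-methylpent-2-en-4-yn-1-ol | C#C/C(C)=C/CO | starting material
9 | (2E)-3-methyl-5-(tributylstannyl)pent-2-en-4-yn-1-ol | CCCC[Sn](CCCC)(CCCC)C#C/C(C)=C/CO | intermediate
10 | (2E,4Z)-5-[chlorobis(cyclopentadienyl)zirconio]-3-methyl-5-(tributylstannyl)penta-2,4-dien-1-olate bound through oxygen to a second chlorozirconocene | CCCC[Sn](CCCC)(CCCC)\C([Zr](Cl)(C1C=CC=C1)C1C=CC=C1)=C/C(C)=C/CO[Zr](Cl)(C1C=CC=C1)C1C=CC=C1 | intermediate (not isolated)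
11 | (2E,4Z)-3-methyl-5-(tributylstannyl)penta-2,4-dien-1-ol | CCCC[Sn](CCCC)(CCCC)\C=C/C(C)=C/CO | intermediate
12 | (2E,4Z)-3-methyl-5-(tributylstannyl)penta-2,4-dienal | CCCC[Sn](CCCC)(CCCC)\C=C/C(C)=C/C=O | intermediate
13 | methyl (2E,3R,4E)-3-(tert-butyldimethylsilyloxy)-5-(dicyclohexylboranyl)-2-[(trifluoromethylsulfonyloxy)methylidene]pent-4-enoate | C1CCCCC1B(C1CCCCC1)/C=C/[C@@H](O[Si](C)(C)C(C)(C)C)/C(C(=O)OC)=C\OS(=O)(=O)C(F)(F)F | intermediate (not isolated)
14 | methyl (2E,3R,4E)-3-(tert-butyldimethylsilyloxy)-5-(methylzincio)-2-[(trifluoromethylsulfonyloxy)methylidene]pent-4-enoate | C[Zn]/C=C/[C@@H](O[Si](C)(C)C(C)(C)C)/C(C(=O)OC)=C\OS(=O)(=O)C(F)(F)F | intermediate (not isolated)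
15 | methyl (2E,3R,4E,6S,7E,9Z)-3-(tert-butyldimethylsilyloxy)-6-hydroxy-8-methyl-10-(tributylstannyl)-2-[(trifluoromethylsulfonyloxy)methylidene]deca-4,7,9-trienoate | CCCC[Sn](CCCC)(CCCC)\C=C/C(C)=C/[C@@H](O)/C=C/[C@@H](O[Si](C)(C)C(C)(C)C)/C(C(=O)OC)=C\OS(=O)(=O)C(F)(F)F | intermediate
16 | methyl (2E,3S)-3-(tert-butyldimethylsilyloxy)-3-{(2S,3R)-3-[(1R,2E,4Z)-1-hydroxy-3-methyl-5-(tributylstannyl)penta-2,4-dienyl]oxiran-2-yl}-2-[(trifluoromethylsulfonyloxy)methylidene]propanoate | CCCC[Sn](CCCC)(CCCC)\C=C/C(C)=C/[C@@H](O)[C@H]1O[C@@H]1[C@@H](O[Si](C)(C)C(C)(C)C)/C(C(=O)OC)=C\OS(=O)(=O)C(F)(F)F | intermediate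
17 | open-chain (4R,5R,6S,7R,8S,9S)-4,5:7,8-diepoxy-6-hydroxy-9-silyloxy seco compound with C1 E-enol triflate and C2 Z-vinylstannane (target numbering) | CCCC[Sn](CCCC)(CCCC)\C=C/[C@@]1(C)O[C@@H]1[C@@H](O)[C@H]2O[C@@H]2[C@@H](O[Si](C)(C)C(C)(C)C)/C(C(=O)OC)=C\OS(=O)(=O)C(F)(F)F | intermediate
18 | methyl (1(10)E,2Z,4R,5R,6S,7R,8S,9S)-9-(tert-butyldimethylsilyloxy)-4,5:7,8-diepoxy-6-hydroxy-4-methylcyclodeca-1(10),2-diene-10-carboxylate (target numbering) | O[C@H]1[C@H]2O[C@@H]2[C@@H](O[Si](C)(C)C(C)(C)C)/C(C(=O)OC)=C\C=C/[C@@]2(C)O[C@H]12 | intermediate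
19 | (diethoxyphosphoryl)acetic acid | CCOP(=O)(OCC)CC(=O)O | starting material
20 | 6-O-[(diethoxyphosphoryl)acetyl] ester of 18 | CCOP(=O)(OCC)CC(=O)O[C@H]1[C@H]2O[C@@H]2[C@@H](O[Si](C)(C)C(C)(C)C)/C(C(=O)OC)=C\C=C/[C@@]2(C)O[C@H]12 | intermediate
21 | 11-(diethoxyphosphoryl) analogue of 22 with C11 sp3 and no C13 (C11 epimers) | CCOP(=O)(OCC)C1C(=O)O[C@H]2[C@H]1[C@H](O)[C@@H](O[Si](C)(C)C(C)(C)C)/C(C(=O)OC)=C\C=C/[C@@]1(C)O[C@H]21 | intermediate (not isolated)
22 | methyl (1(10)E,2Z,4R,5R,6S,7R,8S,9S)-9-(tert-butyldimethylsilyloxy)-4,5-epoxy-8-hydroxygermacra-1(10),2,11(13)-trien-12,6-olid-14-oate | C=C1C(=O)O[C@H]2[C@H]1[C@H](O)[C@@H](O[Si](C)(C)C(C)(C)C)/C(C(=O)OC)=C\C=C/[C@@]1(C)O[C@H]21 | intermediate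
23 | methyl angelate (methyl (2Z)-2-methylbut-2-enoate) | C/C=C(/C)C(=O)OC | starting material
24 | (2Z)-2-methylbut-2-en-1-ol | C/C=C(/C)CO | intermediate
25 | [(2R,3S)-2,3-dimethyloxiran-2-yl]methanol | OC[C@@]1(C)O[C@H]1C | intermediate
26 | (2S,3S)-2,3-dimethyloxirane-2-carboxylic acid | OC(=O)[C@@]1(C)O[C@H]1C | intermediate
27 | methyl (1(10)E,2Z,4R,5R,6S,7S,8S,9S)-9-(tert-butyldimethylsilyloxy)-8-[(2S,3S)-2,3-dimethyloxirane-2-carbonyloxy]-4,5-epoxygermacra-1(10),2,11(13)-trien-12,6-olid-14-oate | C=C1C(=O)O[C@H]2[C@H]1[C@H](OC(=O)[C@@]1(C)O[C@H]1C)[C@@H](O[Si](C)(C)C(C)(C)C)/C(C(=O)OC)=C\C=C/[C@@]1(C)O[C@H]21 | intermediate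
28 | methyl (1(10)E,2Z,4R,5R,6S,7R,8S,9S)-8-[(2S,3S)-2,3-dimethyloxirane-2-carbonyloxy]-4,5-epoxy-9-hydroxygermacra-1(10),2,11(13)-trien-12,6-olid-14-oate (CNP0131597.1) | C=C1C(=O)O[C@H]2[C@H]1[C@H](OC(=O)[C@@]1(C)O[C@H]1C)[C@@H](O)/C(C(=O)OC)=C\C=C/[C@@]1(C)O[C@H]21 | target

Total step count: 18. Longest linear sequence: 12 steps (steps 1–4, 8–13, 17 and 18).

Steps most likely to fail

1. Step 11. The ring closure may lose to oligomerisation, or zerovalent palladium may ionise the stannyl-substituted vinyl epoxide before coupling. The fallback sets out from 17 and comes back at 27, and it reverses the order of ring closure and lactone annulation. 17 is esterified with 19 (DCC, DMAP) to the open-chain 6-O-phosphonoacetate F1. NaH and then paraformaldehyde, run dilute so that the carbanion does not substitute the enol triflate of a second molecule, give the open-chain α-phosphono lactone F2 in the flask and from it the open-chain α-methylene lactone F3 with free 8-OH. Steglich esterification with 26 gives the open-chain 8-O-epoxyangelate F4. The same Stille–Migita coupling is then run on a chain already bent by the trans-lactone and the C8 ester, and should give 27.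

2. Step 13. The doubly stabilised, hindered carbanion may open the epoxide too slowly, so that heating brings silyl migration or opening of the 4,5-epoxide. The fallback sets out from 18 and comes back at 22; it uses a non-stabilised ester enolate and a separate methylenation. 18 is acetylated (Ac2O, pyridine, DMAP) to the 6-O-acetate F5. LiHMDS (THF, −78 → 0 °C) forms the lithium enolate, which should open the 7,8-epoxide at C7 at low temperature to the saturated 8-hydroxy lactone F6. Its dianion (LDA, 2.2 equiv) is trapped with Eschenmoser's salt to give the 11-(dimethylaminomethyl) lactone F7. Methyl iodide and then NaHCO3 eliminate trimethylamine through the methiodide F8 to give 22.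

3. Step 8. Facial selectivity at C6 may be poor for this functionalised dienal, giving both C6 epimers. The fallback sets out from 7 and 12 and comes back at 16; it moves the control of C6 from the addition to a kinetic resolution. The alkenylzinc addition is run without the ligand (through 13 and 14) to give the C6-epimeric trienol mixture F9. F9 is treated as in step 9 with D-(−)-DIPT and 0.6 equiv of TBHP. Only the 6S epimer is matched at C7=C8 and should be epoxidised to 16, while the 6R epimer is recovered unchanged.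

Further compounds

F1 | step 11 | open-chain 6-O-[(diethoxyphosphoryl)acetyl] ester of 17 | CCCC[Sn](CCCC)(CCCC)\C=C/[C@@]1(C)O[C@@H]1[C@@H](OC(=O)CP(=O)(OCC)OCC)[C@H]2O[C@@H]2[C@@H](O[Si](C)(C)C(C)(C)C)/C(C(=O)OC)=C\OS(=O)(=O)C(F)(F)F
F2 | step 11 | open-chain α-(diethoxyphosphoryl) lactone with free 8-OH, C1 enol triflate and C2 vinylstannane | CCCC[Sn](CCCC)(CCCC)\C=C/[C@@]1(C)O[C@@H]1[C@H]2OC(=O)C(P(=O)(OCC)OCC)[C@@H]2[C@H](O)[C@@H](O[Si](C)(C)C(C)(C)C)/C(C(=O)OC)=C\OS(=O)(=O)C(F)(F)F
F3 | step 11 | open-chain α-methylene lactone with free 8-OH, C1 enol triflate and C2 vinylstannane | CCCC[Sn](CCCC)(CCCC)\C=C/[C@@]1(C)O[C@@H]1[C@H]2OC(=O)C(=C)[C@@H]2[C@H](O)[C@@H](O[Si](C)(C)C(C)(C)C)/C(C(=O)OC)=C\OS(=O)(=O)C(F)(F)F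
F4 | step 11 | 8-O-[(2S,3S)-2,3-dimethyloxirane-2-carbonyl] ester of F3 | CCCC[Sn](CCCC)(CCCC)\C=C/[C@@]1(C)O[C@@H]1[C@H]2OC(=O)C(=C)[C@@H]2[C@H](OC(=O)[C@@]3(C)O[C@H]3C)[C@@H](O[Si](C)(C)C(C)(C)C)/C(C(=O)OC)=C\OS(=O)(=O)C(F)(F)F
F5 | step 13 | 6-O-acetate of 18 | CC(=O)O[C@H]1[C@H]2O[C@@H]2[C@@H](O[Si](C)(C)C(C)(C)C)/C(C(=O)OC)=C\C=C/[C@@]2(C)O[C@H]12
F6 | step 13 | saturated lactone (C11H2, no C13) with free 8-OH and 9-O-silyl ether | C1C(=O)O[C@H]2[C@H]1[C@H](O)[C@@H](O[Si](C)(C)C(C)(C)C)/C(C(=O)OC)=C\C=C/[C@@]1(C)O[C@H]21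
F7 | step 13 | 11-(dimethylaminomethyl) lactone (C11 epimers) | CN(C)CC1C(=O)O[C@H]2[C@H]1[C@H](O)[C@@H](O[Si](C)(C)C(C)(C)C)/C(C(=O)OC)=C\C=C/[C@@]1(C)O[C@H]21
F8 | step 13 | methiodide of F7 | C[N+](C)(C)CC1C(=O)O[C@H]2[C@H]1[C@H](O)[C@@H](O[Si](C)(C)C(C)(C)C)/C(C(=O)OC)=C\C=C/[C@@]1(C)O[C@H]21.[I-]
F9 | step 8 | C6-epimeric mixture of trienol 15 | CCCC[Sn](CCCC)(CCCC)\C=C/C(C)=C/C(O)/C=C/[C@@H](O[Si](C)(C)C(C)(C)C)/C(C(=O)OC)=C\OS(=O)(=O)C(F)(F)F
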